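Answer two questions about this flask: which species holds most at 80 min, and how much.

all flasks: starting material 0.10 M

| charge | reagent | free catalyst | remark | time |
|---|---|---|---|---|
| Monday's | 1.5 equiv | 1 mol% | the very flask that is asked about, followed so far |  |
| Saturday's | 1.5 equiv | 0.5 mol% | run made earlier |  |
| flask | 1.50 equiv | 1 mol% |  | 80 min |

| run | time / min | catalyst intermediate C / % | starting material / % | product / % |
|---|---|---|---|---|
| Monday's | 2.50 | 1.6 | 92.0 | 8.0 |
| Monday's | 5.00 | 0.6 | 86.9 | 14.5 |
| Monday's | 8.00 | 0 | 77.5 | 20.6 |
| Monday's | 10.0 | 0 | 76.5 | 23.6 |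
| Monday's | 12.0 | 1.2 | 72.3 | 25.4 |
| Monday's | 15.0 | 0 | 67.6 | 32.8 |
| Saturday's | 10.0 | 0.5 | 84.9 | 14.2 |
| Saturday's | 20.0 | 1.2 | 79.6 | 21.8 |
| Saturday's | 30.0 | 1.2 | 72.7 | 27.2 |
| Saturday's | 40.0 | 0 | 68.9 | 29.7 |
| Saturday's | 50.0 | 0 | 67.2 | 31.6 |
| Saturday's | 60.0 | 0 | 66.9 | 34.1 |

(scatter of a reading: 1 percentage point)

* the species that holds most of what was charged as starting material, at 80 min (product / starting material / catalyst intermediate C)
* the largest share itself, whichever of these holds it, in percent of the starting material charged

- the analysis behind the earlier runs scatters by 1 percentage point, standard deviation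

Draw the curve in one coordinate, the reach: the natural log of starting material charged over starting material left, which is the integrated pseudo-first-order exponent. Product passes starting material at a reach of 0.693. Monday's run opens at 0.0334 min⁻¹ and Saturday's at 0.0164 min⁻¹, twice as steep, with 1 mol% of free catalyst against 0.5 mol%. Saturday's run then bends, and its starting material reads 67.2 %, then 66.9 %.

Read that last level as 804 M⁻¹, the level reach per unit of catalyst concentration. Multiplied by this flask's catalyst concentration, it gives a level of 0.804, above the crossing. My reckoning leaves product at 55.2 %.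

The forecast says product at 54 %, within 50 % to 60 %, because “the catalyst appears to die on a clock”.

The flask gives product at 53.2 %, with starting material at 46.8 %.

    reagent + free catalyst ⇌ catalyst intermediate A (K = 1.19 M⁻¹, k = 40.6 M⁻¹ min⁻¹)
    catalyst intermediate A ⇌ by-product + catalyst intermediate B (K = 0.805 M, k = 149 min⁻¹)
    starting material + catalyst intermediate B → catalyst intermediate C (k = 313 M⁻¹ min⁻¹)
    catalyst intermediate C ⇌ free catalyst + product (K = 1.78 M, k = 21.0 min⁻¹)
    reagent ⇌ dormant form (K = 19.8, k = 0.0414 min⁻¹)
    2 catalyst intermediate B → spent catalyst (k = 1060 M⁻¹ min⁻¹)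

At 10.2 min, reagent enters the dormant form at 1.6 times the forward rate at which it meets free catalyst. At 80.0 min, 2.8 % of its charge remains, beside 68.2 % of the catalyst free, so watch [reagent]. The forecast would fail on a run moved beyond 3.2 percentage points downward; 1.29 equiv of reagent moves product by 5 points. At 0.025 M of starting material, same recipe and time, the reach gives 0.201, below the crossing, and 18.2 % product. That neighbour computes to 22.1 % product, with starting material holding most.

All runs stem from a simulated flask for substances that don't exist; the scatter is artificial.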